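**Plan**

Locants: ring C1 (quaternary), C2H2, C3 (OMe), C4=C5, C6 (C=O). The side chain is C8H(CH3)–C7H(OH)–aryl, and C9 is the exocyclic carbon on C1 (CHO, later the allyl CH2).
Enabling feature: in the six-membered ring the C4=C5 double bond lies between the two oxygen-bearing carbons C3 and C6. This is the retron of a [4+2] addition of a 1,4-dioxygenated butadiene to a C1=C2 dienophile.
Cuts, in order: allyl back to CHO (C9–vinyl), then C1–C6 and C2–C3 (cycloaddition), then the C1=C2 methylene (Mannich), then C7–C8 (crotylboration of veratraldehyde).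
Forward: the chain aryl–C7–C8–C1–C9 is built first, and the only carbocycle then closes around C1 in one step. CHO to allyl, C3 inversion and methylation, C6 oxidation and C7 deprotection follow.
Stereochemistry: C7 and C8 come from a reagent-controlled (Z)-crotylboration, and C1 from a chiral oxazaborolidinium catalyst. At C3, the E,E-diene and the endo rule place the oxygen cis to CHO, which is the wrong side. A Mitsunobu inversion therefore turns it over before methylation, and C6 is erased on oxidation.

Key step: step 7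

Remark: (1E,3E)-1,4-diacetoxybuta-1,3-diene is taken as a catalogue compound and is preferred to direct silylation of succinaldehyde, which favours Z-enol ethers. Descriptors in the names of 17 to 29 use the locants above.

**Step 1**
Reactants: 1 cis-but-2-ene; 2 3,4-dimethoxybenzaldehyde
Product: 7 (1S,2R)-1-(3,4-dimethoxyphenyl)-2-methylbut-3-en-1-ol, via (Z)-crotylpotassium 3 (not isolated), via methoxyborate ate complex 4 (not isolated), via (Z)-crotyldiisopinocampheylborane 5 (not isolated), via borinic ester 6 (not isolated)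
Conditions: KOt-Bu, n-BuLi, THF, −78 to −45 °C; (−)-B-methoxydiisopinocampheylborane [from (+)-α-pinene], −78 °C; BF3·OEt2; 2, −78 °C; then NaOH, H2O2, 0 °C to rt
Reagents that add atoms: none
Why: Brown asymmetric crotylboration, in which the closed chair Zimmerman–Traxler transition state converts the Z geometry of 5 into the syn C7/C8 relation and the isopinocampheyl ligands from (+)-α-pinene direct the transfer to the Si face of the aldehyde, giving 7S,8R.

**Step 2**
Reactants: 7 (1S,2R)-1-(3,4-dimethoxyphenyl)-2-methylbut-3-en-1-ol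
Product: 8 (1S,2R)-1-(3,4-dimethoxyphenyl)-2-methyl-1-(triisopropylsilyloxy)but-3-ene
Conditions: i-Pr3SiOTf, 2,6-lutidine, CH2Cl2, 0 °C to rt
Reagents that add atoms: triisopropylsilyl triflate, CC(C)[Si](C(C)C)(C(C)C)OS(=O)(=O)C(F)(F)F
Why: Silyl ether formation with a silyl triflate copes with the flanked benzylic alcohol, and a weakly Lewis-basic, fluoride-labile group is chosen because an acetal would compete for the acid catalyst of step 7 and would need acid for its removal from an easily ionised 3,4-dimethoxybenzylic position.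

**Step 3**
Reactants: 8 (1S,2R)-1-(3,4-dimethoxyphenyl)-2-methyl-1-(triisopropylsilyloxy)but-3-ene
Product: 10 (3R,4S)-4-(3,4-dimethoxyphenyl)-3-methyl-4-(triisopropylsilyloxy)butan-1-ol, via B-alkyl-9-borabicyclononane 9 (not isolated)
Conditions: 9-borabicyclo[3.3.1]nonane, THF, 0 °C to rt; then NaOH, H2O2, 0 °C
Reagents that add atoms: hydrogen peroxide, OO
Why: Hydroboration–oxidation, in which the bulky dialkylborane places boron on the terminal carbon of the monosubstituted alkene and alkaline peroxide exchanges B for OH without touching the silyl ether, so no stereocentre is formed or disturbed.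

**Step 4**
Reactants: 10 (3R,4S)-4-(3,4-dimethoxyphenyl)-3-methyl-4-(triisopropylsilyloxy)butan-1-ol
Product: 11 (3R,4S)-4-(3,4-dimethoxyphenyl)-3-methyl-4-(triisopropylsilyloxy)butanal
Conditions: 2,2,6,6-tetramethylpiperidin-1-oxyl (10 mol %), PhI(OAc)2, CH2Cl2, rt
Reagents that add atoms: none
Why: Oxoammonium (TEMPO) oxidation of a primary alcohol stops at the aldehyde, and C8 is β to the new carbonyl group and so cannot epimerise.

**Step 5**
Reactants: 11 (3R,4S)-4-(3,4-dimethoxyphenyl)-3-methyl-4-(triisopropylsilyloxy)butanal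
Product: 13 (3R,4S)-4-(3,4-dimethoxyphenyl)-3-methyl-2-methylidene-4-(triisopropylsilyloxy)butanal, via Mannich base 12 (not isolated)
Conditions: CH2=NMe2+ I− (Eschenmoser's salt), Et3N, CH2Cl2, rt
Reagents that add atoms: N,N-dimethylmethyleneiminium iodide, C=[N+](C)C.[I-]
Why: Mannich aminomethylation of the aldehyde at its only enolisable carbon, followed by β-elimination of dimethylamine (α-methylenation), installs C2 under a mild amine base that should not move the double bond into conjugation with C8.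

**Step 6**
Reactants: 14 (1E,3E)-1,4-diacetoxybuta-1,3-diene
Product: 16 (1E,3E)-1,4-bis(tert-butyldimethylsilyloxy)buta-1,3-diene, via dilithium butadienediolate 15 (not isolated)
Conditions: MeLi (4.1 equiv), THF, −78 to 0 °C; t-BuMe2SiCl, DMPU, −78 °C to rt
Reagents that add atoms: tert-butyldimethylsilyl chloride, CC(C)(C)[Si](C)(C)Cl
Why: Cleavage of an enol acetate with methyllithium gives the lithium enolate with retention of double-bond geometry and O-silylation traps it, so the fixed E,E geometry of 14 passes unchanged into 16.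

**Step 7**
Reactants: 13 (3R,4S)-4-(3,4-dimethoxyphenyl)-3-methyl-2-methylidene-4-(triisopropylsilyloxy)butanal; 16 (1E,3E)-1,4-bis(tert-butyldimethylsilyloxy)buta-1,3-diene
Product: 17 (1R,3R,6R,7S,8R)-3,6-bis(tert-butyldimethylsilyloxy)-1-[1-(3,4-dimethoxyphenyl)-1-(triisopropylsilyloxy)propan-2-yl]cyclohex-4-ene-1-carbaldehyde (CHO cis to both ring silyloxy groups and side chain trans to them)
Conditions: (S)-1-(2-methylphenyl)-3,3-diphenyltetrahydro-1H,3H-pyrrolo[1,2-c][1,3,2]oxazaborole (20 mol %), (CF3SO2)2NH (18 mol %), 16 (2 equiv), CH2Cl2, −78 to −40 °C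
Reagents that add atoms: none
Why: The N-protonated oxazaborolidine binds the formyl oxygen of 13 (B–O bond plus formyl C–H···O contact), holds the enal s-trans and lowers its LUMO, so the electron-rich diene should add in a normal-demand, concerted but asynchronous Diels–Alder reaction in which C2–C3 bonding leads C1–C6 bonding, the closest known cases being oxazaborolidinium-catalysed additions to 2-alkylacroleins and Lewis-acid-catalysed additions of 2-alkylacroleins to open-chain (E)-1-silyloxy- and 1-carbamoylamino-dienes. The cyclohexene ring closes in one intermolecular event, both diene termini joining C1=C2 suprafacially through a boat-like six-membered transition state. The E,E geometry of 16 is transferred, so the oxygens at C3 and C6 come out cis to each other. Their relation to C1 follows the endo rule, because an open-chain E,E-diene carries no inward-pointing terminal group that could clash with the α-branch (the origin of the exo preference seen with cyclopentadiene and Z-dienes), so formyl lies under the diene, the bulky C8 branch points away from it, and CHO ends cis and the side chain trans to both oxygens. At C1 a phenyl group of the S-configured catalyst covers one π-face and leaves open the face from which C9, C2 and C8 run clockwise, which gives the 1R aldehyde (1S once CHO has become allyl), while the resident C8 centre should add only a weak bias since its rotamers lie close in energy. The step therefore needs endo and facial selectivity, secured by the α-branch and by the catalyst respectively, whereas regiochemistry is no issue because both ends of 16 are equivalent and the s-trans binding also closes the hetero-Diels–Alder channel of the enal.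

**Step 8**
Reactants: 17 the cycloadduct aldehyde; 18 vinylmagnesium bromide
Product: 20 methyl carbonate of the C9 vinyl carbinol (1S,3R,6R,7S,8R; mixture of C9 epimers), via bromomagnesium alkoxide 19 (not isolated)
Conditions: 18, THF, −78 to 0 °C; then ClCO2Me, 0 °C to rt
Reagents that add atoms: methyl chloroformate, COC(=O)Cl
Why: Grignard 1,2-addition to a non-enolisable aldehyde followed by acylation of the magnesium alkoxide in the same flask leaves little time for silyl migration, and the new C9 carbinol centre needs no control because step 9 removes it.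

**Step 9**
Reactants: 20 methyl carbonate of the C9 vinyl carbinol
Product: 21 (1S,3R,6R,7S,8R)-1-allyl-3,6-bis(tert-butyldimethylsilyloxy)-1-[1-(3,4-dimethoxyphenyl)-1-(triisopropylsilyloxy)propan-2-yl]cyclohex-4-ene
Conditions: Pd(OAc)2 (5 mol %), PBu3 (20 mol %), HCO2H, Et3N, THF, 45 °C
Reagents that add atoms: none
Why: Tsuji formate hydrogenolysis, in which zerovalent palladium formed in situ ionises the carbonate, the allyl unit binds palladium through its unhindered terminal carbon, and the formate ligand passes hydride to the internal carbon C9 with loss of CO2, a course for which PBu3 is the ligand of choice and which gives the terminal alkene while the allylic silyl ethers are not ionised.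

**Step 10**
Reactants: 21 the 1-allyl-3,6-bis(silyloxy)cyclohexene
Product: 22 (1S,3R,6R,7S,8R)-1-allyl-6-(tert-butyldimethylsilyloxy)-1-[1-(3,4-dimethoxyphenyl)-1-(triisopropylsilyloxy)propan-2-yl]cyclohex-4-en-3-ol
Conditions: HF·pyridine, pyridine, THF, 0 °C
Reagents that add atoms: none
Why: Sterically differentiated desilylation, since the C3 silyl ether sits next to a CH2 group whereas the C6 silyl ether is neopentyl (next to quaternary C1) and the triisopropylsilyl ether is intrinsically slower, so buffered HF should free C3–OH first.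

**Step 11**
Reactants: 22 the 3R allylic alcohol
Product: 23 (1S,3S,6R,7S,8R)-1-allyl-6-(tert-butyldimethylsilyloxy)-1-[1-(3,4-dimethoxyphenyl)-1-(triisopropylsilyloxy)propan-2-yl]cyclohex-4-en-3-yl 4-nitrobenzoate
Conditions: 4-nitrobenzoic acid, PPh3, DIAD, toluene, 0 °C to rt
Reagents that add atoms: 4-nitrobenzoic acid, O=C(O)c1ccc([N+](=O)[O-])cc1
Why: Mitsunobu reaction, in which the carboxylate displaces the oxyphosphonium group by SN2 and turns C3 from R to S (oxygen now cis to the side chain), while the SN2′ terminus C5 is shielded by the adjacent C6 silyl ether.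

**Step 12**
Reactants: 23 the 3S 4-nitrobenzoate
Product: 24 (1S,3S,6R,7S,8R)-1-allyl-6-(tert-butyldimethylsilyloxy)-1-[1-(3,4-dimethoxyphenyl)-1-(triisopropylsilyloxy)propan-2-yl]cyclohex-4-en-3-ol
Conditions: K2CO3, MeOH, rt
Reagents that add atoms: none
Why: Base-catalysed transesterification cleaves the activated aryl ester at the acyl carbon, so the C3–O bond and its configuration are untouched and both silyl ethers survive.

**Step 13**
Reactants: 24 the 3S allylic alcohol
Product: 26 (1S,3S,6R,7S,8R)-1-allyl-6-(tert-butyldimethylsilyloxy)-1-[1-(3,4-dimethoxyphenyl)-1-(triisopropylsilyloxy)propan-2-yl]-3-methoxycyclohex-4-ene, via sodium alkoxide 25 (not isolated)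
Conditions: NaH, THF, 0 °C; then MeI, 0 °C to rt
Reagents that add atoms: iodomethane, CI
Why: Williamson ether synthesis on the only free hydroxyl group, and silyl transfer from C6–O is not expected because the two oxygens are trans across the ring.

**Step 14**
Reactants: 26 the 3-methoxy-6-silyloxycyclohexene
Product: 27 (1S,3S,6R,7S,8R)-1-allyl-1-[1-(3,4-dimethoxyphenyl)-1-(triisopropylsilyloxy)propan-2-yl]-3-methoxycyclohex-4-en-6-ol
Conditions: HF·pyridine, THF, rt
Reagents that add atoms: none
Why: Acid-type fluoride desilylation removes a tert-butyldimethylsilyl ether much faster than a secondary triisopropylsilyl ether, so the hindered C6–OH should be freed while C7 stays protected.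

**Step 15**
Reactants: 27 the C6 allylic alcohol
Product: 28 (1S,3S,7S,8R)-1-allyl-1-[1-(3,4-dimethoxyphenyl)-1-(triisopropylsilyloxy)propan-2-yl]-3-methoxycyclohex-4-en-6-one
Conditions: 1,1,1-triacetoxy-1,1-dihydro-1,2-benziodoxol-3(1H)-one (Dess–Martin periodinane), CH2Cl2, 0 °C to rt
Reagents that add atoms: none
Why: Dess–Martin oxidation tolerates hindered allylic alcohols and gives the C4=C5–C6=O enone under nearly neutral conditions, and C1 is quaternary so no α-epimerisation or elimination path exists.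

**Step 16**
Reactants: 28 the silyl-protected enone
Product: 29 (4S,6S)-6-allyl-6-[(1S,2R)-1-(3,4-dimethoxyphenyl)-1-hydroxypropan-2-yl]-4-methoxycyclohex-2-en-1-one (target; 1S,3S,7S,8R in the locants used here)
Conditions: Bu4NF, AcOH, THF, 0 °C to rt
Reagents that add atoms: none
Why: Fluoride desilylation buffered with acetic acid frees C7–OH without the acid that would ionise the electron-rich benzylic position and without the free base that could deconjugate the γ-methoxy enone.

**Compound list**

1 | cis-but-2-ene | C/C=C\C | starting material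
2 | 3,4-dimethoxybenzaldehyde | COc1ccc(C=O)cc1OC | starting material
3 | (Z)-crotylpotassium | C/C=C\[CH2-].[K+] | intermediate
4 | potassium (Z)-crotyl(methoxy)diisopinocampheylborate | C/C=C\C[B-](OC)([C@@H]1C[C@@H]2C[C@H]([C@H]1C)C2(C)C)[C@@H]1C[C@@H]2C[C@H]([C@H]1C)C2(C)C.[K+] | intermediate
5 | (Z)-crotyldiisopinocampheylborane, Ipc from (+)-α-pinene | C/C=C\CB([C@@H]1C[C@@H]2C[C@H]([C@H]1C)C2(C)C)[C@@H]1C[C@@H]2C[C@H]([C@H]1C)C2(C)C | intermediate
6 | diisopinocampheylborinic ester of 7 | C=C[C@@H](C)[C@H](OB([C@@H]1C[C@@H]2C[C@H]([C@H]1C)C2(C)C)[C@@H]1C[C@@H]2C[C@H]([C@H]1C)C2(C)C)c1ccc(OC)c(OC)c1 | intermediate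
7 | (1S,2R)-1-(3,4-dimethoxyphenyl)-2-methylbut-3-en-1-ol | C=C[C@@H](C)[C@H](O)c1ccc(OC)c(OC)c1 | intermediate
8 | (1S,2R)-1-(3,4-dimethoxyphenyl)-2-methyl-1-(triisopropylsilyloxy)but-3-ene | C=C[C@@H](C)[C@H](O[Si](C(C)C)(C(C)C)C(C)C)c1ccc(OC)c(OC)c1 | intermediate
9 | B-alkyl-9-borabicyclo[3.3.1]nonane from 8 | B1(CC[C@@H](C)[C@H](O[Si](C(C)C)(C(C)C)C(C)C)c2ccc(OC)c(OC)c2)C2CCCC1CCC2 | intermediate
10 | (3R,4S)-4-(3,4-dimethoxyphenyl)-3-methyl-4-(triisopropylsilyloxy)butan-1-ol | OCC[C@@H](C)[C@H](O[Si](C(C)C)(C(C)C)C(C)C)c1ccc(OC)c(OC)c1 | intermediate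
11 | (3R,4S)-4-(3,4-dimethoxyphenyl)-3-methyl-4-(triisopropylsilyloxy)butanal | O=CC[C@@H](C)[C@H](O[Si](C(C)C)(C(C)C)C(C)C)c1ccc(OC)c(OC)c1 | intermediate
12 | 2-(dimethylaminomethyl) derivative of 11 (C2 epimers) | O=CC(CN(C)C)[C@@H](C)[C@H](O[Si](C(C)C)(C(C)C)C(C)C)c1ccc(OC)c(OC)c1 | intermediate
13 | (3R,4S)-4-(3,4-dimethoxyphenyl)-3-methyl-2-methylidene-4-(triisopropylsilyloxy)butanal | C=C(C=O)[C@@H](C)[C@H](O[Si](C(C)C)(C(C)C)C(C)C)c1ccc(OC)c(OC)c1 | intermediate
14 | (1E,3E)-1,4-diacetoxybuta-1,3-diene | CC(=O)O/C=C/C=C/OC(C)=O | starting material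
15 | dilithium (1E,3E)-buta-1,3-diene-1,4-diolate | [Li+].[Li+].[O-]/C=C/C=C/[O-] | intermediate
16 | (1E,3E)-1,4-bis(tert-butyldimethylsilyloxy)buta-1,3-diene | CC(C)(C)[Si](C)(C)O/C=C/C=C/O[Si](C)(C)C(C)(C)C | intermediate
17 | endo cycloadduct aldehyde (1R,3R,6R,7S,8R) | O=C[C@@]1([C@@H](C)[C@H](O[Si](C(C)C)(C(C)C)C(C)C)c2ccc(OC)c(OC)c2)C[C@@H](O[Si](C)(C)C(C)(C)C)C=C[C@H]1O[Si](C)(C)C(C)(C)C | intermediate
18 | vinylmagnesium bromide | C=C[Mg]Br | starting material
19 | bromomagnesium alkoxide of the C9 vinyl carbinol (C9 epimers) | C=CC(O[Mg]Br)[C@@]1([C@@H](C)[C@H](O[Si](C(C)C)(C(C)C)C(C)C)c2ccc(OC)c(OC)c2)C[C@@H](O[Si](C)(C)C(C)(C)C)C=C[C@H]1O[Si](C)(C)C(C)(C)C | intermediate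
20 | methyl carbonate of the C9 vinyl carbinol (C9 epimers) | C=CC(OC(=O)OC)[C@@]1([C@@H](C)[C@H](O[Si](C(C)C)(C(C)C)C(C)C)c2ccc(OC)c(OC)c2)C[C@@H](O[Si](C)(C)C(C)(C)C)C=C[C@H]1O[Si](C)(C)C(C)(C)C | intermediate
21 | 1-allyl-3,6-bis(tert-butyldimethylsilyloxy)cyclohex-4-ene (1S,3R,6R,7S,8R) | C=CC[C@@]1([C@@H](C)[C@H](O[Si](C(C)C)(C(C)C)C(C)C)c2ccc(OC)c(OC)c2)C[C@@H](O[Si](C)(C)C(C)(C)C)C=C[C@H]1O[Si](C)(C)C(C)(C)C | intermediate
22 | 3R allylic alcohol (1S,3R,6R,7S,8R) | C=CC[C@@]1([C@@H](C)[C@H](O[Si](C(C)C)(C(C)C)C(C)C)c2ccc(OC)c(OC)c2)C[C@@H](O)C=C[C@H]1O[Si](C)(C)C(C)(C)C | intermediate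
23 | 3S 4-nitrobenzoate (1S,3S,6R,7S,8R) | C=CC[C@@]1([C@@H](C)[C@H](O[Si](C(C)C)(C(C)C)C(C)C)c2ccc(OC)c(OC)c2)C[C@H](OC(=O)c2ccc([N+](=O)[O-])cc2)C=C[C@H]1O[Si](C)(C)C(C)(C)C | intermediate
24 | 3S allylic alcohol (1S,3S,6R,7S,8R) | C=CC[C@@]1([C@@H](C)[C@H](O[Si](C(C)C)(C(C)C)C(C)C)c2ccc(OC)c(OC)c2)C[C@H](O)C=C[C@H]1O[Si](C)(C)C(C)(C)C | intermediate
25 | sodium alkoxide of 24 | C=CC[C@@]1([C@@H](C)[C@H](O[Si](C(C)C)(C(C)C)C(C)C)c2ccc(OC)c(OC)c2)C[C@H]([O-])C=C[C@H]1O[Si](C)(C)C(C)(C)C.[Na+] | intermediate
26 | 3S methyl ether (1S,3S,6R,7S,8R) | C=CC[C@@]1([C@@H](C)[C@H](O[Si](C(C)C)(C(C)C)C(C)C)c2ccc(OC)c(OC)c2)C[C@H](OC)C=C[C@H]1O[Si](C)(C)C(C)(C)C | intermediate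
27 | C6 allylic alcohol (1S,3S,6R,7S,8R) | C=CC[C@@]1([C@@H](C)[C@H](O[Si](C(C)C)(C(C)C)C(C)C)c2ccc(OC)c(OC)c2)C[C@H](OC)C=C[C@H]1O | intermediate
28 | C7-O-triisopropylsilyl enone (1S,3S,7S,8R) | C=CC[C@@]1([C@@H](C)[C@H](O[Si](C(C)C)(C(C)C)C(C)C)c2ccc(OC)c(OC)c2)C[C@H](OC)C=CC1=O | intermediate
29 | (4S,6S)-6-allyl-6-[(1S,2R)-1-(3,4-dimethoxyphenyl)-1-hydroxypropan-2-yl]-4-methoxycyclohex-2-en-1-one | C=CC[C@@]1([C@@H](C)[C@H](O)c2ccc(OC)c(OC)c2)C[C@H](OC)C=CC1=O | target

Total step count: 16
Longest linear sequence: 15 (steps 1 to 5 and 7 to 16)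

**Steps most likely to fail**

**1. Step 7.** Bond formation at the fully substituted C1, next to the branched C8, may be slower than acid-induced desilylation and oligomerisation of the doubly oxygenated diene. The C8 branch may also erode the face selection of the catalyst.

Fallback (sets out from 13, comes back at 22): the C3 oxygen is taken out of the cycloaddition.
- Crotonaldehyde is silylated (t-BuMe2SiOTf, Et3N, Et2O) to (E)-1-(tert-butyldimethylsilyloxy)buta-1,3-diene F1, a smaller and sturdier diene.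
- Under the same catalyst it should add to 13 with ortho and endo orientation, forming the same C1–C6 and C2–C3 bonds, to give the 6-silyloxycyclohex-4-ene-1-carbaldehyde F2.
- Vinylmagnesium bromide followed by methyl chloroformate gives the C9 allylic methyl carbonate F3.
- Formate hydrogenolysis as in step 9 gives the 1-allyl-6-silyloxycyclohex-4-ene F4.
- Riley-type allylic hydroxylation (SeO2 cat., t-BuOOH, CH2Cl2) then attacks C3, the only unhindered allylic CH2 of the disubstituted ring alkene, and leads to 22. Any 3S epimer formed beside it is 24 and re-enters at step 13.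

**2. Step 10.** Cleavage may not stop after the first silyl group, or may be slow and unselective between C3 and C6.

Fallback (sets out from 21, comes back at 23): the differentiation is moved from the desilylation to the substitution.
- Both ring silyl ethers are removed (HF·pyridine, THF, rt; the triisopropylsilyl ether stays) to give the cis-cyclohex-4-ene-3,6-diol F5.
- The Mitsunobu reaction with 4-nitrobenzoic acid can engage only C3–OH, because SN2 at the neopentyl C6 is blocked. It gives the 3S 4-nitrobenzoate with free C6 hydroxyl F6.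
- t-BuMe2SiOTf and 2,6-lutidine then silylate C6–OH and give 23.

**3. Step 8.** The alkoxide formed next to the cis C6 silyl ether may take over that silyl group before it is acylated. Acylation (and later ionisation) at a carbon attached to quaternary C1 may also be sluggish.

Fallback (sets out from 17, comes back at 21): no alkoxide is formed and the two carbons arrive by two Wittig reactions.
- (Methoxymethyl)triphenylphosphonium chloride and KN(SiMe3)2 in THF give the 1-(2-methoxyvinyl) enol ether F7.
- Hg(OAc)2 in aqueous THF hydrolyses it to the homologous (formylmethyl) aldehyde F8.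
- Methylenetriphenylphosphorane converts this into 21.

**Further compounds**

F1 | step 7 | (E)-1-(tert-butyldimethylsilyloxy)buta-1,3-diene | C=C/C=C/O[Si](C)(C)C(C)(C)C
F2 | step 7 | (1R,6R,7S,8R)-6-(tert-butyldimethylsilyloxy)-1-[1-(3,4-dimethoxyphenyl)-1-(triisopropylsilyloxy)propan-2-yl]cyclohex-4-ene-1-carbaldehyde | O=C[C@@]1([C@@H](C)[C@H](O[Si](C(C)C)(C(C)C)C(C)C)c2ccc(OC)c(OC)c2)CCC=C[C@H]1O[Si](C)(C)C(C)(C)C
F3 | step 7 | methyl carbonate of the C9 vinyl carbinol from F2 (C9 epimers) | C=CC(OC(=O)OC)[C@@]1([C@@H](C)[C@H](O[Si](C(C)C)(C(C)C)C(C)C)c2ccc(OC)c(OC)c2)CCC=C[C@H]1O[Si](C)(C)C(C)(C)C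
F4 | step 7 | (1R,6R,7S,8R)-1-allyl-6-(tert-butyldimethylsilyloxy)-1-[1-(3,4-dimethoxyphenyl)-1-(triisopropylsilyloxy)propan-2-yl]cyclohex-4-ene | C=CC[C@@]1([C@@H](C)[C@H](O[Si](C(C)C)(C(C)C)C(C)C)c2ccc(OC)c(OC)c2)CCC=C[C@H]1O[Si](C)(C)C(C)(C)C
F5 | step 10 | (1S,3R,6R,7S,8R)-1-allyl-1-[1-(3,4-dimethoxyphenyl)-1-(triisopropylsilyloxy)propan-2-yl]cyclohex-4-ene-3,6-diol | C=CC[C@@]1([C@@H](C)[C@H](O[Si](C(C)C)(C(C)C)C(C)C)c2ccc(OC)c(OC)c2)C[C@@H](O)C=C[C@H]1O
F6 | step 10 | (1S,3S,6R,7S,8R)-1-allyl-6-hydroxy-1-[1-(3,4-dimethoxyphenyl)-1-(triisopropylsilyloxy)propan-2-yl]cyclohex-4-en-3-yl 4-nitrobenzoate | C=CC[C@@]1([C@@H](C)[C@H](O[Si](C(C)C)(C(C)C)C(C)C)c2ccc(OC)c(OC)c2)C[C@H](OC(=O)c2ccc([N+](=O)[O-])cc2)C=C[C@H]1O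
F7 | step 8 | 1-(2-methoxyvinyl) analogue of 17 (E/Z mixture; ring and side chain as in 17) | COC=C[C@@]1([C@@H](C)[C@H](O[Si](C(C)C)(C(C)C)C(C)C)c2ccc(OC)c(OC)c2)C[C@@H](O[Si](C)(C)C(C)(C)C)C=C[C@H]1O[Si](C)(C)C(C)(C)C
F8 | step 8 | 1-(formylmethyl) analogue of 17 (ring and side chain as in 17) | O=CC[C@@]1([C@@H](C)[C@H](O[Si](C(C)C)(C(C)C)C(C)C)c2ccc(OC)c(OC)c2)C[C@@H](O[Si](C)(C)C(C)(C)C)C=C[C@H]1O[Si](C)(C)C(C)(C)C
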